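## Assumptions
- The SMILES has 20 C atoms before the ring closure. The last is the ring carbon, so the side chain is n‑nonadecyl (C19H39). The target is 5‑hydroxy‑2‑methoxy‑6‑nonadecyl‑1,4‑benzoquinone, C26H44O4.
- The target has no stereocentres, so "single enantiomer" has no consequence. The only stereocentre in the route is the carbinol carbon of 6 and 8, which is racemic and is destroyed in Step 6.
- Di‑tert‑butyl squarate, 1‑bromononadecane and 2‑chloro‑1,1‑dimethoxyethane are treated as commercial.

## Retrosynthesis
1. Remove the tert‑butyl group from 5‑OtBu‑2‑OMe‑6‑nonadecylquinone 9 to unmask the C5‑OH (last step).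
2. Form the fully substituted quinone in one step by a Moore thermal ring expansion of a 4‑hydroxy‑4‑(methoxyethynyl)cyclobutenone (8). The ring expansion fixes the OMe / H / OtBu / alkyl pattern by construction, so no late C–H alkylation or regioselective methylation is needed.
3. Make 8 from di‑tert‑butyl squarate by Grignard addition, then acid‑induced loss of one tBu group to give the alkyl‑alkoxy‑cyclobutenedione 7. LiC≡COMe then adds to the carbonyl next to the C–OtBu carbon.
4. The four‑membered ring is already present in the squarate, and the only ring formed is the benzoquinone ring (Step 6).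

## Route

**Step 1**
Reactants: 1 (2‑chloro‑1,1‑dimethoxyethane)
Product: 2 (methoxyacetylene)
Conditions: NaNH2 (3 equiv), liq. NH3, –33 °C; distil the volatile product into cold THF
Reagents that add atoms: none
Why: Double dehydrohalogenation/elimination of the chloroacetal (via the 1,1‑dimethoxyethene, then loss of MeO–) gives the terminal ynol ether, by analogy with the classic ethoxyacetylene preparation. No stereocentre is involved.

**Step 2**
Reactants: 3 (1‑bromononadecane)
Product: 4 (nonadecylmagnesium bromide)
Conditions: Mg turnings, I2 (cat.), THF, 45 °C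
Reagents that add atoms: Mg, [Mg]
Why: Standard Grignard formation. The Grignard is poorly soluble, so it is kept dilute (about 0.2 M) and warm and used at once.

**Step 3**
Reactants: 4 (nonadecylmagnesium bromide) and 5 (di‑tert‑butyl squarate, 3,4‑di‑tert‑butoxycyclobut‑3‑ene‑1,2‑dione)
Product: 6 (4‑hydroxy‑4‑nonadecyl‑2,3‑di‑tert‑butoxycyclobut‑2‑en‑1‑one, racemic)
Conditions: 4 (0.2 M in THF, about 30 °C) added dropwise by cannula to 5 in THF, –40 °C, 1 h; sat. aq. NH4Cl
Reagents that add atoms: none (the Grignard is reactant 4; the NH4Cl quench adds only H)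
Why: 1,2‑Addition of an organometallic to a squarate diester (Liebeskind squarate addition) gives a tertiary 4‑hydroxycyclobutenone. The remaining vinylogous‑ester carbonyl is too deactivated for a second addition. The new carbinol stereocentre is racemic and is later destroyed.

**Step 4**
Reactants: 6
Product: 7 (3‑tert‑butoxy‑4‑nonadecylcyclobut‑3‑ene‑1,2‑dione)
Conditions: TFA (1.5 equiv), CH2Cl2, 0 °C, 20 min; aq. NaHCO3 wash
Reagents that add atoms: none
Why: Acid ionises the tertiary OH to give a cyclobutenyl cation. The tBuO group on the distal carbon stabilises it as an oxocarbenium, which loses isobutene to give the dione (Liebeskind hydroxycyclobutenone → alkylcyclobutenedione rearrangement). The net loss is tBuOH. The OtBu on the carbon next to the new alkyl‑bearing carbon survives this short, mild acid exposure.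

**Step 5**
Reactants: 7 and 2 (methoxyacetylene)
Product: 8 (3‑tert‑butoxy‑4‑hydroxy‑4‑(methoxyethynyl)‑2‑nonadecylcyclobut‑2‑en‑1‑one, racemic)
Conditions: 2 + n‑BuLi (1.0 equiv), THF, –78 °C, 30 min; add 7, –78 °C, 1 h; aq. NH4Cl; chromatography on Et3N‑deactivated silica
Reagents that add atoms: none (n‑BuLi only deprotonates 2, and the work‑up adds H)
Why: The carbonyl next to the C–OtBu carbon is the more electrophilic one. The other carbonyl is a vinylogous‑ester carbonyl, deactivated and flanked by the nonadecyl chain. The lithium ynolate‑type acetylide therefore adds regioselectively (Liebeskind regiochemistry) to give the tertiary propargylic alcohol. The carbinol stereocentre is racemic.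

**Step 6**
Reactants: 8
Product: 9 (5‑tert‑butoxy‑2‑methoxy‑6‑nonadecyl‑1,4‑benzoquinone)
Conditions: toluene (0.02 M), BHT (cat.), Ar, 110 °C, 3 h
Reagents that add atoms: none
Why: Moore rearrangement. 4π‑Electrocyclic ring opening of the cyclobutenone gives an (alkynyl)vinylketene. The ketene carbon closes onto the methoxy‑bearing alkyne carbon to form a diradical, and transfer of the carbinol O–H hydrogen to the other radical centre gives the quinone directly. The ketene‑derived C=O ends up flanked by C–OMe and the alkyl‑bearing carbon. The former carbinol carbon becomes the C=O flanked by C–OtBu and the quinone C–H. The carbinol stereocentre is destroyed here.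

**Step 7**
Reactants: 9
Product: 10 (Irisoquin‑C, 5‑hydroxy‑2‑methoxy‑6‑nonadecyl‑1,4‑benzoquinone)
Conditions: TFA/CH2Cl2 (1:4), 0 °C → rt, 2 h; evaporate and recrystallise
Reagents that add atoms: none (the tBu group leaves as isobutene)
Why: The vinylogous tert‑butyl ester is cleaved by E1 loss of isobutene. The methyl vinylogous ester is stable to TFA, so only the 5‑OH is unmasked.

**Final checks**
- Atom balance:
  - 6 is C31H58O4 and 7 is C27H48O3, a difference of tBuOH.
  - 7 (C27H48O3) + 2 (C3H4O) = 8 (C30H52O4).
  - 9 is an isomer of 8.
  - 9 – C4H8 = 10 (C26H44O4).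
- Ring substitution in 10 matches the target SMILES: C1(=O) flanked by C2‑OMe and C6‑alkyl, C3‑H, C4(=O) flanked by C3‑H and C5‑OH.
- The C19 chain is untouched throughout.
- The OtBu group survives Steps 3 to 6 (briefly exposed to TFA in Step 4), and OMe survives throughout.

## Compound list
1 | 2‑chloro‑1,1‑dimethoxyethane | ClCC(OC)OC | starting material
2 | methoxyacetylene | COC#C | intermediate (reagent)
3 | 1‑bromononadecane | CCCCCCCCCCCCCCCCCCCBr | starting material
4 | nonadecylmagnesium bromide | CCCCCCCCCCCCCCCCCCC[Mg]Br | intermediate (reagent)
5 | di‑tert‑butyl squarate | CC(C)(C)OC1=C(OC(C)(C)C)C(=O)C1=O | starting material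
6 | 4‑hydroxy‑4‑nonadecyl‑2,3‑di‑tert‑butoxycyclobut‑2‑enone (racemic) | CCCCCCCCCCCCCCCCCCCC1(O)C(=O)C(OC(C)(C)C)=C1OC(C)(C)C | intermediate
7 | 3‑tert‑butoxy‑4‑nonadecylcyclobut‑3‑ene‑1,2‑dione | CCCCCCCCCCCCCCCCCCCC1=C(OC(C)(C)C)C(=O)C1=O | intermediate
8 | 3‑tert‑butoxy‑4‑hydroxy‑4‑(methoxyethynyl)‑2‑nonadecylcyclobut‑2‑enone (racemic) | CCCCCCCCCCCCCCCCCCCC1=C(OC(C)(C)C)C(O)(C#COC)C1=O | intermediate
9 | 5‑tert‑butoxy‑2‑methoxy‑6‑nonadecyl‑1,4‑benzoquinone | CCCCCCCCCCCCCCCCCCCC1=C(OC(C)(C)C)C(=O)C=C(OC)C1=O | intermediate
10 | Irisoquin‑C (achiral) | CCCCCCCCCCCCCCCCCCCC1=C(O)C(=O)C=C(OC)C1=O | target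

## Step count
- Total steps: 7, including two reagent preparations (Steps 1 and 2).
- Longest linear sequence: 6 steps, 3 → 4 → 6 → 7 → 8 → 9 → 10 (Steps 2, 3, 4, 5, 6, 7). The methoxyacetylene branch (Steps 1 and 5 to 7) is shorter.

## Three steps most likely to fail
1. **Step 6 (Moore ring expansion of an alkoxy‑alkynyl, tBu‑ether substrate).** Risks are thermal loss of the tBu group, ynol‑ether decomposition, competing ketene dimerisation, or diversion to a cyclopentenedione.
   - Fallback (different approach): abandon the cyclobutenone. Take 2,5‑dihydroxy‑1,4‑benzoquinone and do a reductive alkylation with nonadecanal (Knoevenagel‑type condensation, then reduction with Na2S2O4 or a Hantzsch ester). Then regioselectively methylate the OH remote from the alkyl chain (TMSCHN2 or MeI/Ag2O), following the known embelin 5‑O‑methylation pattern.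
2. **Step 4 (selective acid rearrangement that keeps one tBu).** Over‑acidification would give the squaric acid monoester, and the ionisation could be sluggish.
   - Fallback (different approach): make 7 by cross‑coupling. Start from 3‑chloro‑4‑tert‑butoxycyclobutenedione (from squaryl dichloride and tBuOH) and couple it with B‑nonadecyl‑9‑BBN under Pd catalysis (B‑alkyl Suzuki coupling).
3. **Step 5 (lithium methoxyacetylide addition and the acid‑sensitivity of ynol ether 8).** Methoxyacetylene is volatile, 8 can hydrolyse to an ester, and the regioselectivity of addition may be imperfect.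
   - Fallback (different approach): add lithium TMS‑acetylide instead, then desilylate and run the Moore step. This gives the 2‑H quinone (5‑OtBu‑6‑nonadecyl). Introduce the 2‑OMe by Lewis‑acid‑catalysed conjugate addition of MeOH to the more electrophilic C4 carbonyl's β‑carbon (C2, para to the OtBu donor), followed by Ag2O re‑oxidation to 9.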